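**Retrosynthetic overview**
1. The target is the C8–C2′ dehydro-dimer of acacetin. All carbon comes from 2,4,6-trihydroxyacetophenone 1 (as its dibenzyl ether 2, both A rings) and 4-methoxybenzaldehyde 3 (both B rings), each used twice.
2. First pyranone ring: 2 + 3 → chalcone 4 → flavanone 5 (in flask) → flavone 6.
3. Key disconnection, biaryl bond C8–C2′: twofold C–H coupling of 6 with a second molecule of 3 (ortho to CHO) → biaryl aldehyde 7 (proposed new method).
4. Second pyranone ring: 7 + 2 → chalcone 8 → flavanone 9 (in flask) → tetrabenzyl biflavone 10.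
5. Last: hydrogenolysis of the four benzyl ethers → target 11.

Assumption: the SMILES has no stereodescriptor and the molecule has no stereocentre, so the compound is made as drawn; the C8–C2′ biaryl axis is unassigned and is not controlled.

**Route**

Step 1
Reactants: 1 2,4,6-trihydroxyacetophenone [1-(2,4,6-trihydroxyphenyl)ethan-1-one, dried monohydrate]
Product: 2 1-[2,4-bis(benzyloxy)-6-hydroxyphenyl]ethan-1-one
Conditions: BnBr (2.1 equiv), K2CO3 (2.2 equiv), DMF, 0 °C → rt
Reagents that add atoms: benzyl bromide (BrCc1ccccc1)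
Why: Williamson ether synthesis in which the 4-OH and one of the two equivalent ortho-OH groups are benzylated, while the remaining ortho-OH is held back by its hydrogen bond to the acetyl carbonyl, so alkylation stops at the dibenzyl ether.

Step 2
Reactants: 2 1-[2,4-bis(benzyloxy)-6-hydroxyphenyl]ethan-1-one; 3 4-methoxybenzaldehyde
Product: 4 (E)-1-[2,4-bis(benzyloxy)-6-hydroxyphenyl]-3-(4-methoxyphenyl)prop-2-en-1-one
Conditions: KOH (50% aq.), EtOH/THF, rt, 24 h
Reagents that add atoms: none
Why: Claisen–Schmidt (crossed aldol) condensation in which the methyl ketone of 2 is the only enolisable partner and 3 the only electrophile, and E1cB loss of water gives the conjugated (E)-enone as the thermodynamic alkene.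

Step 3
Reactants: 4 (E)-1-[2,4-bis(benzyloxy)-6-hydroxyphenyl]-3-(4-methoxyphenyl)prop-2-en-1-one
Product: 6 di-O-benzylacacetin [5,7-bis(benzyloxy)-2-(4-methoxyphenyl)-4H-chromen-4-one], via racemic flavanone 5 (not isolated)
Conditions: I2 (10 mol %), DMSO, 130 °C, 3 h
Reagents that add atoms: none
Why: Iodine-catalysed oxidative cyclisation of a 2′-hydroxychalcone, in which the single free phenol closes by oxa-Michael addition to flavanone 5, iodine dehydrogenates C2–C3 and DMSO reoxidises the HI formed, so only one flavone regioisomer can arise.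

Step 4
Reactants: 6 5,7-bis(benzyloxy)-2-(4-methoxyphenyl)-4H-chromen-4-one; 3 4-methoxybenzaldehyde (second use, 4 equiv)
Product: 7 2-[5,7-bis(benzyloxy)-2-(4-methoxyphenyl)-4-oxo-4H-chromen-8-yl]-4-methoxybenzaldehyde
Conditions: Pd(OAc)2 (10 mol %), 2-amino-2-methylpropanoic acid (40 mol %), AgOAc (2.5 equiv), (CF3)2CHOH/AcOH (9:1), 90 °C
Reagents that add atoms: none
Why: Proposed new method: a twofold C–H (cross-dehydrogenative) biaryl coupling in which the amino acid co-catalyst condenses reversibly with 3 to a transient imine whose nitrogen and carboxylate hold divalent palladium for ortho C–H cleavage (a fused 5,5-palladacycle with one free site); this electrophilic aryl–palladium species then palladates the most nucleophilic and least hindered arene C–H of 6, namely C8–H between the ring oxygen and the 7-benzyloxy group (the site where 5,7-dialkoxyflavones are iodinated, whereas C6 is flanked by two benzyloxy groups and C3 is deactivated by the carbonyl), by electrophilic aromatic substitution or concerted metalation–deprotonation; C–C reductive elimination gives the biaryl and zerovalent palladium, which AgOAc reoxidises, and imine hydrolysis frees 7 and the amine; homocoupling of 3 is disfavoured because its ring is electron-poor, excess 3 keeps the flavone limiting, and fluorenone formation from 7 is blocked because both positions ortho to the new bond on the flavone ring are substituted; the closest known reaction types are divalent-palladium-catalysed ortho C–H arylation of benzaldehydes with aryl iodides through transient imine directing groups and directed dehydrogenative arylation of anilides or benzamides with electron-rich arenes.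

Step 5
Reactants: 7 2-[5,7-bis(benzyloxy)-2-(4-methoxyphenyl)-4-oxo-4H-chromen-8-yl]-4-methoxybenzaldehyde; 2 1-[2,4-bis(benzyloxy)-6-hydroxyphenyl]ethan-1-one (second use, 1.2 equiv)
Product: 8 5,7-bis(benzyloxy)-8-{2-[(E)-3-(2,4-bis(benzyloxy)-6-hydroxyphenyl)-3-oxoprop-1-en-1-yl]-5-methoxyphenyl}-2-(4-methoxyphenyl)-4H-chromen-4-one
Conditions: KOH (50% aq.), EtOH/THF, 0 °C → rt
Reagents that add atoms: none
Why: Claisen–Schmidt condensation again, in which the potassium enolate of 2 adds to the only aldehyde present and loses water to the (E)-chalcone, while the chromone of unit 1 and the benzyl and methyl ethers are expected to tolerate cold ethanolic KOH.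

Step 6
Reactants: 8 5,7-bis(benzyloxy)-8-{2-[(E)-3-(2,4-bis(benzyloxy)-6-hydroxyphenyl)-3-oxoprop-1-en-1-yl]-5-methoxyphenyl}-2-(4-methoxyphenyl)-4H-chromen-4-one
Product: 10 5,7-bis(benzyloxy)-8-{2-[5,7-bis(benzyloxy)-4-oxo-4H-chromen-2-yl]-5-methoxyphenyl}-2-(4-methoxyphenyl)-4H-chromen-4-one, via flavanone–flavone intermediate 9 (not isolated)
Conditions: I2 (10 mol %), DMSO, 130 °C, 3 h
Reagents that add atoms: none
Why: The same iodine-catalysed oxidative cyclisation as in step 3, in which oxa-Michael closure through the only free phenol gives flavanone 9 and iodine/DMSO dehydrogenates it to the second chromone, the first chromone and the ethers being stable under these conditions.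

Step 7
Reactants: 10 5,7-bis(benzyloxy)-8-{2-[5,7-bis(benzyloxy)-4-oxo-4H-chromen-2-yl]-5-methoxyphenyl}-2-(4-methoxyphenyl)-4H-chromen-4-one
Product: 11 8-[2-(5,7-dihydroxy-4-oxo-4H-chromen-2-yl)-5-methoxyphenyl]-5,7-dihydroxy-2-(4-methoxyphenyl)-4H-chromen-4-one (target)
Conditions: H2 (1 atm), 10% Pd/C, THF/MeOH (1:1), rt
Reagents that add atoms: none
Why: Catalytic hydrogenolysis of the four aryl benzyl ethers on Pd/C is far faster than hydrogenation of the vinylogous-ester C2=C3 bonds of the two chromones and does not touch aryl methyl ethers, so both methoxy groups stay and no stereocentre is created.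

**Compound list**
1 | 2,4,6-trihydroxyacetophenone [1-(2,4,6-trihydroxyphenyl)ethan-1-one] | CC(=O)c1c(O)cc(O)cc1O | starting material
2 | 1-[2,4-bis(benzyloxy)-6-hydroxyphenyl]ethan-1-one | CC(=O)c1c(O)cc(OCc2ccccc2)cc1OCc1ccccc1 | intermediate
3 | 4-methoxybenzaldehyde | COc1ccc(C=O)cc1 | starting material
4 | (E)-1-[2,4-bis(benzyloxy)-6-hydroxyphenyl]-3-(4-methoxyphenyl)prop-2-en-1-one | COc1ccc(/C=C/C(=O)c2c(O)cc(OCc3ccccc3)cc2OCc2ccccc2)cc1 | intermediate
5 | racemic 5,7-bis(benzyloxy)-2-(4-methoxyphenyl)chroman-4-one (flavanone, not isolated) | COc1ccc(C2CC(=O)c3c(OCc4ccccc4)cc(OCc4ccccc4)cc3O2)cc1 | intermediate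
6 | 5,7-bis(benzyloxy)-2-(4-methoxyphenyl)-4H-chromen-4-one | COc1ccc(-c2cc(=O)c3c(OCc4ccccc4)cc(OCc4ccccc4)cc3o2)cc1 | intermediate
7 | 2-[5,7-bis(benzyloxy)-2-(4-methoxyphenyl)-4-oxo-4H-chromen-8-yl]-4-methoxybenzaldehyde | COc1ccc(-c2cc(=O)c3c(OCc4ccccc4)cc(OCc4ccccc4)c(-c4cc(OC)ccc4C=O)c3o2)cc1 | intermediate
8 | 5,7-bis(benzyloxy)-8-{2-[(E)-3-(2,4-bis(benzyloxy)-6-hydroxyphenyl)-3-oxoprop-1-en-1-yl]-5-methoxyphenyl}-2-(4-methoxyphenyl)-4H-chromen-4-one | COc1ccc(-c2cc(=O)c3c(OCc4ccccc4)cc(OCc4ccccc4)c(-c4cc(OC)ccc4/C=C/C(=O)c4c(O)cc(OCc5ccccc5)cc4OCc4ccccc4)c3o2)cc1 | intermediate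
9 | 5,7-bis(benzyloxy)-8-{2-[5,7-bis(benzyloxy)-4-oxochroman-2-yl]-5-methoxyphenyl}-2-(4-methoxyphenyl)-4H-chromen-4-one (flavanone carbon unassigned, stereoisomer mixture, not isolated) | COc1ccc(-c2cc(=O)c3c(OCc4ccccc4)cc(OCc4ccccc4)c(-c4cc(OC)ccc4C4CC(=O)c5c(OCc6ccccc6)cc(OCc6ccccc6)cc5O4)c3o2)cc1 | intermediate
10 | 5,7-bis(benzyloxy)-8-{2-[5,7-bis(benzyloxy)-4-oxo-4H-chromen-2-yl]-5-methoxyphenyl}-2-(4-methoxyphenyl)-4H-chromen-4-one | COc1ccc(-c2cc(=O)c3c(OCc4ccccc4)cc(OCc4ccccc4)c(-c4cc(OC)ccc4-c4cc(=O)c5c(OCc6ccccc6)cc(OCc6ccccc6)cc5o4)c3o2)cc1 | intermediate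
11 | 8-[2-(5,7-dihydroxy-4-oxo-4H-chromen-2-yl)-5-methoxyphenyl]-5,7-dihydroxy-2-(4-methoxyphenyl)-4H-chromen-4-one | COc1ccc(-c2cc(=O)c3c(O)cc(O)c(-c4cc(OC)ccc4-c4cc(=O)c5c(O)cc(O)cc5o4)c3o2)cc1 | target

**Totals**
Total step count: 7. Longest linear sequence: 7 steps (1 → 2 → 4 → 6 → 7 → 8 → 10 → 11; compounds 2 and 3 are each used twice).

**Three steps most likely to fail, with fallbacks**

Step 4, the proposed twofold C–H coupling, is the main risk: no turnover, palladation at C6 or C3, or oxidative homocoupling of 6. The fallback uses known chemistry, sets out from 6 and comes back at 7. Electrophilic iodination of 6 with I2/AgO2CCF3 in CH2Cl2 at rt, which for fully O-alkylated 5,7-dioxygenated flavones goes to C8, gives 5,7-bis(benzyloxy)-8-iodo-2-(4-methoxyphenyl)-4H-chromen-4-one F1. Suzuki–Miyaura coupling of F1 with commercial (2-formyl-5-methoxyphenyl)boronic acid (Pd(OAc)2, SPhos, K3PO4, toluene/H2O, 90 °C) then returns to the route at 7.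

Step 5 may fail because aqueous KOH can open the pyranone of unit 1 or because the ortho-aryl aldehyde condenses poorly. The fallback sets out from 7 and comes back at 10, bypassing 8 and 9, by a Baker–Venkataraman approach:
- Oxidation of 7 (NaClO2, NaH2PO4, 2-methylbut-2-ene, t-BuOH/THF/H2O) gives 2-[5,7-bis(benzyloxy)-2-(4-methoxyphenyl)-4-oxo-4H-chromen-8-yl]-4-methoxybenzoic acid F2.
- Esterification with phenol 2 (DCC, DMAP, CH2Cl2) gives 2-acetyl-3,5-bis(benzyloxy)phenyl 2-[5,7-bis(benzyloxy)-2-(4-methoxyphenyl)-4-oxo-4H-chromen-8-yl]-4-methoxybenzoate F3.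
- Acyl transfer with the non-nucleophilic base LiN(SiMe3)2 (THF, −78 °C → rt) gives 1-[2,4-bis(benzyloxy)-6-hydroxyphenyl]-3-{2-[5,7-bis(benzyloxy)-2-(4-methoxyphenyl)-4-oxo-4H-chromen-8-yl]-4-methoxyphenyl}propane-1,3-dione F4.
- Acid cyclodehydration of F4 (p-TsOH·H2O cat., toluene, 90 °C) closes the second pyranone and gives 10.

Step 7 may saturate a chromone C2=C3 bond or stall when partly debenzylated material precipitates on the catalyst. The fallback sets out from 10 and comes back directly at 11 without hydrogen. The four benzyl ethers are cleaved with BCl3 and pentamethylbenzene as benzyl-cation scavenger (CH2Cl2, −78 → −40 °C, MeOH quench). At this temperature the aryl methyl ethers and both enone double bonds are left alone. New compounds on this way: none F0.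

**Further compounds**
F1 | step 4 | 5,7-bis(benzyloxy)-8-iodo-2-(4-methoxyphenyl)-4H-chromen-4-one | COc1ccc(-c2cc(=O)c3c(OCc4ccccc4)cc(OCc4ccccc4)c(I)c3o2)cc1
F2 | step 5 | 2-[5,7-bis(benzyloxy)-2-(4-methoxyphenyl)-4-oxo-4H-chromen-8-yl]-4-methoxybenzoic acid | COc1ccc(-c2cc(=O)c3c(OCc4ccccc4)cc(OCc4ccccc4)c(-c4cc(OC)ccc4C(=O)O)c3o2)cc1
F3 | step 5 | 2-acetyl-3,5-bis(benzyloxy)phenyl 2-[5,7-bis(benzyloxy)-2-(4-methoxyphenyl)-4-oxo-4H-chromen-8-yl]-4-methoxybenzoate | COc1ccc(-c2cc(=O)c3c(OCc4ccccc4)cc(OCc4ccccc4)c(-c4cc(OC)ccc4C(=O)Oc4cc(OCc5ccccc5)cc(OCc5ccccc5)c4C(C)=O)c3o2)cc1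
F4 | step 5 | 1-[2,4-bis(benzyloxy)-6-hydroxyphenyl]-3-{2-[5,7-bis(benzyloxy)-2-(4-methoxyphenyl)-4-oxo-4H-chromen-8-yl]-4-methoxyphenyl}propane-1,3-dione | COc1ccc(-c2cc(=O)c3c(OCc4ccccc4)cc(OCc4ccccc4)c(-c4cc(OC)ccc4C(=O)CC(=O)c4c(O)cc(OCc5ccccc5)cc4OCc4ccccc4)c3o2)cc1
F0 | step 7 | none | none
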